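The route cuts ring C of unit 1 (the flavone linked through C6) at three bonds: C8a–O1, C4a–C4 and O1–C2. Ring A of that unit carries O1 on C8a, the C4 carbonyl on the neighbouring C4a, and an oxygen on C5 beside C4a. This contiguous 1,2,3-pattern is what oxygen-then-acyl addition across a 3-alkoxyaryne produces. A single fluoride-triggered operation therefore joins 3-(4-methoxyphenyl)propiolic acid to a C4a≡C8a aryne and closes the pyranone. The precursor is the finished, isopropyl-protected unit 2 flavone. At C8'' it bears an aryl ring with SiMe3 on C4a, OTf on C8a and isopropoxy groups on C5 and C7. A Negishi coupling assembles it.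

Key step: step 11

Remark on the chemistry: the target string carries no descriptor for the hindered C6–C8'' biaryl axis and has no stereocentre, so the compound is made as the racemic mixture of atropisomers.

Step 1
Reactants: 1 2',6'-dihydroxy-4'-methoxyacetophenone
Product: 2 2'-hydroxy-6'-isopropoxy-4'-methoxyacetophenone
Conditions: 2-bromopropane (1.1 equiv), K2CO3, DMF, 50 °C
Reagents that add atoms: 2-bromopropane, CC(C)Br
Why: Williamson ether synthesis; once one of the two equivalent ortho hydroxyls is alkylated, the other is held in a strong hydrogen bond to the acetyl oxygen, so the reaction should stop at the mono-ether.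

Step 2
Reactants: 2 2'-hydroxy-6'-isopropoxy-4'-methoxyacetophenone
Product: 3 2'-hydroxy-3'-iodo-6'-isopropoxy-4'-methoxyacetophenone
Conditions: NIS (1.05 equiv), CF3CO2H (cat.), MeCN, 0 °C to rt
Reagents that add atoms: N-iodosuccinimide, O=C1CCC(=O)N1I
Why: Electrophilic aromatic iodination; all three oxygen substituents activate both free positions, but C3' lies beside the small chelated hydroxyl whereas C5' is walled in by methoxy and isopropoxy groups, and the 4',6'-dimethoxy analogue is known to iodinate at C3'.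

Step 3
Reactants: 3 2'-hydroxy-3'-iodo-6'-isopropoxy-4'-methoxyacetophenone, 4 4-methoxybenzaldehyde
Product: 5 (E)-1-(2-hydroxy-3-iodo-6-isopropoxy-4-methoxyphenyl)-3-(4-methoxyphenyl)prop-2-en-1-one
Conditions: KOH (aq), EtOH, rt
Reagents that add atoms: none
Why: Claisen–Schmidt condensation; the ketone enolate adds to the non-enolisable aldehyde and E1cB dehydration gives the conjugated enone in its more stable E geometry, while the aryl iodide and the ethers are inert to cold alkali.

Step 4
Reactants: 5 (E)-1-(2-hydroxy-3-iodo-6-isopropoxy-4-methoxyphenyl)-3-(4-methoxyphenyl)prop-2-en-1-one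
Product: 7 8-iodo-5-isopropoxy-7-methoxy-2-(4-methoxyphenyl)-4H-chromen-4-one, via flavanone 6 (not isolated)
Conditions: I2 (10 mol %), DMSO, 120 °C
Reagents that add atoms: none
Why: Iodine-catalysed oxidative cyclisation of a 2'-hydroxychalcone; the only free hydroxyl closes the ring by 6-endo-trig oxa-Michael addition, alpha-iodination and loss of HI dehydrogenate flavanone 6, DMSO re-oxidises HI, and the iodine beside that hydroxyl necessarily becomes C8–I.

Step 5
Reactants: 8 2-bromoresorcinol
Product: 9 2-bromo-1,3-diisopropoxybenzene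
Conditions: 2-bromopropane (3 equiv), K2CO3, DMF, 70 °C
Reagents that add atoms: 2-bromopropane, CC(C)Br
Why: Double Williamson ether synthesis on a diphenol that offers no competing nucleophilic site; the aryl bromide is inert.

Step 6
Reactants: 9 2-bromo-1,3-diisopropoxybenzene
Product: 11 4-bromo-3,5-diisopropoxyphenol, via pinacol boronate 10 (not isolated)
Conditions: [Ir(OMe)(cod)]2 (1.5 mol %), dtbpy (3 mol %), B2pin2 (0.6 equiv), THF, 80 °C; then 30% H2O2, aq NaOH, 0 °C to rt
Reagents that add atoms: bis(pinacolato)diboron, CC1(C)OB(B2OC(C)(C)C(C)(C)O2)OC1(C)C (boron and pinacol of 10); hydrogen peroxide, OO (phenol oxygen of 11)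
Why: Sterically controlled iridium-catalysed aromatic C–H borylation followed by boronate oxidation; only C5–H has no ortho substituent, aryl bromides are tolerated, and the shift of the aryl group from boron to oxygen places the hydroxyl exactly para to bromine.

Step 7
Reactants: 11 4-bromo-3,5-diisopropoxyphenol
Product: 12 4-bromo-2-iodo-3,5-diisopropoxyphenol
Conditions: NIS (1.0 equiv), CH2Cl2, −20 °C to 0 °C
Reagents that add atoms: N-iodosuccinimide, O=C1CCC(=O)N1I
Why: Electrophilic iodination ortho to a free phenol; C2 and C6 are the only open positions and are equivalent, so one equivalent of NIS at low temperature should give a single mono-iodide.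

Step 8
Reactants: 12 4-bromo-2-iodo-3,5-diisopropoxyphenol
Product: 16 [4-bromo-3,5-diisopropoxy-2-(trimethylsilyl)phenoxy]trimethylsilane, via aryl silyl ether 13 (not isolated), via aryllithium 14 (not isolated), via lithium phenoxide 15 (not isolated)
Conditions: (Me3Si)2NH, THF, 70 °C, evaporate; n-BuLi (1.05 equiv), THF, −78 °C; Me3SiCl, −78 °C to rt
Reagents that add atoms: hexamethyldisilazane, C[Si](C)(C)N[Si](C)(C)C (the SiMe3 that ends on carbon); chlorotrimethylsilane, C[Si](C)(C)Cl (the SiMe3 on oxygen); n-butyllithium, [Li]CCCC (lithium of 14 and 15 only)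
Why: Halogen–lithium exchange followed by retro-Brook rearrangement; iodine exchanges far faster than bromine at −78 °C, the ortho-lithiated silyl ether 14 passes silicon from oxygen to carbon (1,3-shift driven by phenoxide formation) as in the standard route to o-silylphenols, and Me3SiCl caps phenoxide 15 for the next organometallic step.

Step 9
Reactants: 16 [4-bromo-3,5-diisopropoxy-2-(trimethylsilyl)phenoxy]trimethylsilane, 7 8-iodo-5-isopropoxy-7-methoxy-2-(4-methoxyphenyl)-4H-chromen-4-one
Product: 20 8-[4-hydroxy-2,6-diisopropoxy-3-(trimethylsilyl)phenyl]-5-isopropoxy-7-methoxy-2-(4-methoxyphenyl)-4H-chromen-4-one, via aryllithium 17 (not isolated), via arylzinc chloride 18 (not isolated), via silyl ether 19 (not isolated)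
Conditions: 16 (1.3 equiv), n-BuLi, THF, −78 °C; ZnCl2, −78 °C to rt; 7, Pd2(dba)3 (2.5 mol %), RuPhos (10 mol %), THF, 65 °C; then MeOH, K2CO3 (cat.), 0 °C
Reagents that add atoms: n-butyllithium, [Li]CCCC (lithium of 17 only); zinc dichloride, Cl[Zn]Cl (zinc and chlorine of 18 only)
Why: Negishi cross-coupling; bromine–lithium exchange fixes the metal at the carbon between the two isopropoxy groups, the arylzinc chloride does not add to the pyranone, zerovalent palladium carrying a bulky dialkylbiarylphosphine is the established catalyst type for biaryls bearing four ortho substituents, the anhydrous neutral medium avoids the protodemetalation typical of 2,6-dialkoxyarylboron reagents and spares the C–Si bond, and brief methanolysis removes only the O-silyl group.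

Step 10
Reactants: 20 8-[4-hydroxy-2,6-diisopropoxy-3-(trimethylsilyl)phenyl]-5-isopropoxy-7-methoxy-2-(4-methoxyphenyl)-4H-chromen-4-one
Product: 21 3,5-diisopropoxy-4-[5-isopropoxy-7-methoxy-2-(4-methoxyphenyl)-4-oxo-4H-chromen-8-yl]-2-(trimethylsilyl)phenyl trifluoromethanesulfonate
Conditions: PhNTf2 (1.3 equiv), DBU, MeCN–CH2Cl2, 0 °C to rt
Reagents that add atoms: N-phenylbis(trifluoromethanesulfonimide), O=S(=O)(N(c1ccccc1)S(=O)(=O)C(F)(F)F)C(F)(F)F
Why: O-Sulfonylation of a phenoxide by a mild triflyl-transfer reagent, the usual last step in making o-silylaryl triflates; PhNTf2 touches neither the pyranone carbonyl nor the ethers, and no fluoride is present that could release the aryne early.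

Step 11
Reactants: 21 3,5-diisopropoxy-4-[5-isopropoxy-7-methoxy-2-(4-methoxyphenyl)-4-oxo-4H-chromen-8-yl]-2-(trimethylsilyl)phenyl trifluoromethanesulfonate, 22 3-(4-methoxyphenyl)propiolic acid
Product: 26 5,7-diisopropoxy-6-[5-isopropoxy-7-methoxy-2-(4-methoxyphenyl)-4-oxo-4H-chromen-8-yl]-2-(4-methoxyphenyl)-4H-chromen-4-one, via cesium propiolate 23 (not isolated), via aryne 24 (not isolated), via ynone phenoxide 25 (not isolated)
Conditions: 22 (1.5 equiv), CsF (4 equiv), THF, sealed tube, 125 °C
Reagents that add atoms: cesium fluoride, [Cs+].[F-] (cesium of 23 and 25 only)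
Why: Fluoride attacks silicon and triflate departs to give aryne 24; carboxylate 23 adds through oxygen at C8a, the resulting C4a aryl anion attacks the adjacent ester carbonyl, and the strained four-membered alkoxide opens to the o-acylphenoxide 25, a net insertion into the acyl C–O bond. Phenoxide 25 then adds to the ynone carbon C2, and protonation at C3 by the bifluoride formed from the acid proton completes the pyranone. The closest known reaction type is the fluoride-induced insertion of arynes into carboxylic acids, which gives o-hydroxyaryl ketones and, with arylpropiolic acids, flavones directly. Ring C closes in the 6-endo-dig mode, a conjugate addition that gives a carbonyl-stabilised allenolate, whereas 5-exo-dig closure to the aurone would leave an unstabilised vinyl anion. No stereocentre is formed and the biaryl axis stays racemic. The step needs oxygen attack at C8a and not at C4a: the sigma-withdrawing C5 isopropoxy group distorts the aryne so that C8a is the electrophilic terminus and the charge developing on C4a is stabilised, C8a is also the open side (C8–H), and hot THF with sparingly soluble CsF keeps the aryne dilute and favours acyl transfer over protonation of the aryl anion.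

Step 12
Reactants: 26 5,7-diisopropoxy-6-[5-isopropoxy-7-methoxy-2-(4-methoxyphenyl)-4-oxo-4H-chromen-8-yl]-2-(4-methoxyphenyl)-4H-chromen-4-one
Product: 27 5,7-dihydroxy-6-[5-hydroxy-7-methoxy-2-(4-methoxyphenyl)-4-oxo-4H-chromen-8-yl]-2-(4-methoxyphenyl)-4H-chromen-4-one (CNP0146326.0)
Conditions: BCl3 (1 M in CH2Cl2, 8 equiv), CH2Cl2, −78 °C to rt; then H2O
Reagents that add atoms: none
Why: Lewis acid ether cleavage; BCl3 binds the ether oxygens and the secondary isopropyl groups leave as 2-chloropropane much faster than methyl groups, the C5 and C5'' ethers being further activated by chelation to the C4 and C4'' carbonyls, whereas none of the three methoxy groups has a neighbouring carbonyl, and the mild conditions give no opening and reclosure of the pyranone (Wessely–Moser rearrangement).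

Compound list
1 | 2',6'-dihydroxy-4'-methoxyacetophenone | CC(=O)c1c(O)cc(OC)cc1O | starting material
2 | 2'-hydroxy-6'-isopropoxy-4'-methoxyacetophenone | CC(=O)c1c(O)cc(OC)cc1OC(C)C | intermediate
3 | 2'-hydroxy-3'-iodo-6'-isopropoxy-4'-methoxyacetophenone | CC(=O)c1c(O)c(I)c(OC)cc1OC(C)C | intermediate
4 | 4-methoxybenzaldehyde | COc1ccc(C=O)cc1 | starting material
5 | (E)-1-(2-hydroxy-3-iodo-6-isopropoxy-4-methoxyphenyl)-3-(4-methoxyphenyl)prop-2-en-1-one | COc1ccc(/C=C/C(=O)c2c(O)c(I)c(OC)cc2OC(C)C)cc1 | intermediate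
6 | 8-iodo-5-isopropoxy-7-methoxy-2-(4-methoxyphenyl)chroman-4-one (racemic, not isolated) | COc1ccc(C2CC(=O)c3c(OC(C)C)cc(OC)c(I)c3O2)cc1 | intermediate
7 | 8-iodo-5-isopropoxy-7-methoxy-2-(4-methoxyphenyl)-4H-chromen-4-one | COc1ccc(-c2cc(=O)c3c(OC(C)C)cc(OC)c(I)c3o2)cc1 | intermediate
8 | 2-bromoresorcinol | Oc1cccc(O)c1Br | starting material
9 | 2-bromo-1,3-diisopropoxybenzene | CC(C)Oc1cccc(OC(C)C)c1Br | intermediate
10 | 2-(4-bromo-3,5-diisopropoxyphenyl)-4,4,5,5-tetramethyl-1,3,2-dioxaborolane (not isolated) | CC(C)Oc1cc(B2OC(C)(C)C(C)(C)O2)cc(OC(C)C)c1Br | intermediate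
11 | 4-bromo-3,5-diisopropoxyphenol | CC(C)Oc1cc(O)cc(OC(C)C)c1Br | intermediate
12 | 4-bromo-2-iodo-3,5-diisopropoxyphenol | CC(C)Oc1cc(O)c(I)c(OC(C)C)c1Br | intermediate
13 | (4-bromo-2-iodo-3,5-diisopropoxyphenoxy)trimethylsilane (not isolated) | CC(C)Oc1cc(O[Si](C)(C)C)c(I)c(OC(C)C)c1Br | intermediate
14 | 3-bromo-2,4-diisopropoxy-6-(trimethylsilyloxy)phenyllithium (not isolated) | CC(C)Oc1cc(O[Si](C)(C)C)c([Li])c(OC(C)C)c1Br | intermediate
15 | lithium 4-bromo-3,5-diisopropoxy-2-(trimethylsilyl)phenoxide (not isolated) | [Li+].[O-]c1cc(OC(C)C)c(Br)c(OC(C)C)c1[Si](C)(C)C | intermediate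
16 | [4-bromo-3,5-diisopropoxy-2-(trimethylsilyl)phenoxy]trimethylsilane | CC(C)Oc1cc(O[Si](C)(C)C)c([Si](C)(C)C)c(OC(C)C)c1Br | intermediate
17 | 2,6-diisopropoxy-3-(trimethylsilyl)-4-(trimethylsilyloxy)phenyllithium (not isolated) | CC(C)Oc1cc(O[Si](C)(C)C)c([Si](C)(C)C)c(OC(C)C)c1[Li] | intermediate
18 | [2,6-diisopropoxy-3-(trimethylsilyl)-4-(trimethylsilyloxy)phenyl]zinc chloride (not isolated) | CC(C)Oc1cc(O[Si](C)(C)C)c([Si](C)(C)C)c(OC(C)C)c1[Zn]Cl | intermediate
19 | 8-[2,6-diisopropoxy-3-(trimethylsilyl)-4-(trimethylsilyloxy)phenyl]-5-isopropoxy-7-methoxy-2-(4-methoxyphenyl)-4H-chromen-4-one (not isolated) | COc1ccc(-c2cc(=O)c3c(OC(C)C)cc(OC)c(-c4c(OC(C)C)cc(O[Si](C)(C)C)c([Si](C)(C)C)c4OC(C)C)c3o2)cc1 | intermediate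
20 | 8-[4-hydroxy-2,6-diisopropoxy-3-(trimethylsilyl)phenyl]-5-isopropoxy-7-methoxy-2-(4-methoxyphenyl)-4H-chromen-4-one | COc1ccc(-c2cc(=O)c3c(OC(C)C)cc(OC)c(-c4c(OC(C)C)cc(O)c([Si](C)(C)C)c4OC(C)C)c3o2)cc1 | intermediate
21 | 3,5-diisopropoxy-4-[5-isopropoxy-7-methoxy-2-(4-methoxyphenyl)-4-oxo-4H-chromen-8-yl]-2-(trimethylsilyl)phenyl trifluoromethanesulfonate | C[Si](C)(C)c1c(OS(=O)(=O)C(F)(F)F)cc(OC(C)C)c(-c2c(OC)cc(OC(C)C)c3c(=O)cc(-c4ccc(OC)cc4)oc23)c1OC(C)C | intermediate
22 | 3-(4-methoxyphenyl)propiolic acid | COc1ccc(C#CC(=O)O)cc1 | starting material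
23 | cesium 3-(4-methoxyphenyl)propiolate (not isolated) | [Cs+].[O-]C(=O)C#Cc1ccc(OC)cc1 | intermediate
24 | 8-(2,6-diisopropoxy-3,4-didehydrophenyl)-5-isopropoxy-7-methoxy-2-(4-methoxyphenyl)-4H-chromen-4-one, the C4a≡C8a aryne (not isolated) | CC(C)OC1=C(c2c(OC)cc(OC(C)C)c3c(=O)cc(-c4ccc(OC)cc4)oc23)C(OC(C)C)=CC#C1 | intermediate
25 | cesium 3,5-diisopropoxy-4-[5-isopropoxy-7-methoxy-2-(4-methoxyphenyl)-4-oxo-4H-chromen-8-yl]-2-[3-(4-methoxyphenyl)propioloyl]phenoxide (not isolated) | [Cs+].[O-]c1cc(OC(C)C)c(-c2c(OC)cc(OC(C)C)c3c(=O)cc(-c4ccc(OC)cc4)oc23)c(OC(C)C)c1C(=O)C#Cc1ccc(OC)cc1 | intermediate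
26 | 5,7-diisopropoxy-6-[5-isopropoxy-7-methoxy-2-(4-methoxyphenyl)-4-oxo-4H-chromen-8-yl]-2-(4-methoxyphenyl)-4H-chromen-4-one | COc1ccc(-c2cc(=O)c3c(OC(C)C)c(-c4c(OC)cc(OC(C)C)c5c(=O)cc(-c6ccc(OC)cc6)oc45)c(OC(C)C)cc3o2)cc1 | intermediate
27 | 5,7-dihydroxy-6-[5-hydroxy-7-methoxy-2-(4-methoxyphenyl)-4-oxo-4H-chromen-8-yl]-2-(4-methoxyphenyl)-4H-chromen-4-one (CNP0146326.0) | COc1ccc(-c2cc(=O)c3c(O)c(-c4c(OC)cc(O)c5c(=O)cc(-c6ccc(OC)cc6)oc45)c(O)cc3o2)cc1 | target

Total step count: 12.
Longest linear sequence: 8 steps (steps 5–12; the branch through steps 1–4 and 9–12 is equally long).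

Steps most likely to fail

1. Step 11.
- What may go wrong: the C4a aryl anion may be protonated before the acyl group migrates, which leaves plain O-arylation. The propiolate may lose CO2 at 125 °C. The last closure may stray into the 5-exo mode.
- Fallback: it sets out from 20 and comes back at 26.
- Ipso-iododesilylation of 20 with ICl (CH2Cl2, −78 °C) should exchange SiMe3 for iodine. This gives 8-(4-hydroxy-3-iodo-2,6-diisopropoxyphenyl)-5-isopropoxy-7-methoxy-2-(4-methoxyphenyl)-4H-chromen-4-one F1.
- A palladium-catalysed carbonylative Sonogashira coupling of F1 with 4-ethynylanisole follows (CO, PdCl2(dppf), Et2NH, 60–100 °C). It should give the free o-hydroxyaryl ynone 8-{4-hydroxy-2,6-diisopropoxy-3-[3-(4-methoxyphenyl)propioloyl]phenyl}-5-isopropoxy-7-methoxy-2-(4-methoxyphenyl)-4H-chromen-4-one F2.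
- The secondary amine closes F2 in the same flask by 6-endo addition to 26.
- The only free oxygen lies para to the biaryl bond, so the C6 linkage is kept.

2. Step 9.
- What may go wrong: transmetalation and reductive elimination at a centre with four ortho substituents may be slow. Hydrodeiodination of the flavone and homocoupling would then take over.
- Fallback: it sets out from 16, passes through 17, and comes back at 20. The nucleophile is changed from zinc to an isolable boron reagent.
- Aryllithium 17 is trapped with 2-isopropoxy-4,4,5,5-tetramethyl-1,3,2-dioxaborolane. This gives [3,5-diisopropoxy-4-(4,4,5,5-tetramethyl-1,3,2-dioxaborolan-2-yl)-2-(trimethylsilyl)phenoxy]trimethylsilane F3.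
- Methanolic work-up converts F3 into 3,5-diisopropoxy-4-(4,4,5,5-tetramethyl-1,3,2-dioxaborolan-2-yl)-2-(trimethylsilyl)phenol F4, which can be purified.
- Suzuki–Miyaura coupling of F4 with 7 (Pd(OAc)2, SPhos, K3PO4, toluene–H2O, 80 °C) should then give 20.

3. Step 8.
- What may go wrong: the halogens may scramble through competing bromine–lithium exchange. The aryllithium may also be quenched by a proton before the silyl shift.
- Fallback: it sets out from 11 and comes back at 16. It replaces halogen–metal exchange by directed ortho-metalation.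
- Carbamoylation of 11 (ClC(O)NEt2, K2CO3, MeCN) gives 4-bromo-3,5-diisopropoxyphenyl N,N-diethylcarbamate F5.
- Deprotonation of F5 between the carbamate and the isopropoxy group with LiN(iPr)2 in the presence of Me3SiCl (THF, −78 °C, in situ quench) gives 4-bromo-3,5-diisopropoxy-2-(trimethylsilyl)phenyl N,N-diethylcarbamate F6. The bromide has no ortho hydrogen and is not exchanged by the amide base.
- Reductive cleavage of F6 with Cp2Zr(H)Cl (THF, rt) gives 4-bromo-3,5-diisopropoxy-2-(trimethylsilyl)phenol F7.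
- Silylation of F7 with (Me3Si)2NH gives 16.

Further compounds
F1 | step 11 | 8-(4-hydroxy-3-iodo-2,6-diisopropoxyphenyl)-5-isopropoxy-7-methoxy-2-(4-methoxyphenyl)-4H-chromen-4-one | COc1ccc(-c2cc(=O)c3c(OC(C)C)cc(OC)c(-c4c(OC(C)C)cc(O)c(I)c4OC(C)C)c3o2)cc1
F2 | step 11 | 8-{4-hydroxy-2,6-diisopropoxy-3-[3-(4-methoxyphenyl)propioloyl]phenyl}-5-isopropoxy-7-methoxy-2-(4-methoxyphenyl)-4H-chromen-4-one | COc1ccc(C#CC(=O)c2c(O)cc(OC(C)C)c(-c3c(OC)cc(OC(C)C)c4c(=O)cc(-c5ccc(OC)cc5)oc34)c2OC(C)C)cc1
F3 | step 9 | [3,5-diisopropoxy-4-(4,4,5,5-tetramethyl-1,3,2-dioxaborolan-2-yl)-2-(trimethylsilyl)phenoxy]trimethylsilane | CC(C)Oc1cc(O[Si](C)(C)C)c([Si](C)(C)C)c(OC(C)C)c1B2OC(C)(C)C(C)(C)O2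
F4 | step 9 | 3,5-diisopropoxy-4-(4,4,5,5-tetramethyl-1,3,2-dioxaborolan-2-yl)-2-(trimethylsilyl)phenol | CC(C)Oc1cc(O)c([Si](C)(C)C)c(OC(C)C)c1B2OC(C)(C)C(C)(C)O2
F5 | step 8 | 4-bromo-3,5-diisopropoxyphenyl N,N-diethylcarbamate | CCN(CC)C(=O)Oc1cc(OC(C)C)c(Br)c(OC(C)C)c1
F6 | step 8 | 4-bromo-3,5-diisopropoxy-2-(trimethylsilyl)phenyl N,N-diethylcarbamate | CCN(CC)C(=O)Oc1cc(OC(C)C)c(Br)c(OC(C)C)c1[Si](C)(C)C
F7 | step 8 | 4-bromo-3,5-diisopropoxy-2-(trimethylsilyl)phenol | CC(C)Oc1cc(O)c([Si](C)(C)C)c(OC(C)C)c1Br
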